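**Retrosynthetic overview**

1. Cryptomerin B is reached by BCl3 unmasking (two benzyl ethers and the carbonyl-chelated 5-methyl ether) of a fully protected biflavone. The pyranone of the 5,7-dioxygenated flavone (unit B) is cut at O1–C2 to a 2'-hydroxychalcone, and this to a flavone aldehyde plus 2,4-bis(benzyloxy)-6-hydroxyacetophenone.
2. Feature and key disconnection: in the 4-methoxyphenyl flavone (unit A) the two fusion atoms C4a and C8a stand side by side, C4a beside the oxygen-bearing C5 and C8a beside C8–H. This pair is read as the triple bond of a 3-methoxyaryne, so C8a–O1, C4a–C4 and O1–C2 are cut together, giving an o-silylaryl triflate and 3-(4-methoxyphenyl)propiolic acid.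
3. The silyl triflate derives from the symmetric 4-aryloxy-3,5-dimethoxyphenol (ortho bromination, retro-Brook shift, triflation). That phenol comes from 4-bromo-2,6-dimethoxyphenol and 4-fluorobenzaldehyde by SNAr, acetalization and palladium-catalysed hydroxylation.
4. Ring order: the diaryl ether is made first, then the pyranone of unit A (step 6), then the pyranone of unit B (step 10).

Key step: step 6

Remark: the target has no stereocentre; the only stereo-element on the way is the E double bond of the chalcone intermediate, which is consumed in the following step.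

**Route**

Step 1
Reactants: 1 4-bromo-2,6-dimethoxyphenol; 2 4-fluorobenzaldehyde
Product: 3 4-(4-bromo-2,6-dimethoxyphenoxy)benzaldehyde
Conditions: K2CO3, DMF, 140 °C
Reagents that add atoms: none
Why: Nucleophilic aromatic substitution (SNAr): the para-formyl group activates fluoride displacement by the hindered 2,6-dimethoxyphenoxide, and the aryl bromide is inert under these conditions.

Step 2
Reactants: 3 4-(4-bromo-2,6-dimethoxyphenoxy)benzaldehyde
Product: 4 2-[4-(4-bromo-2,6-dimethoxyphenoxy)phenyl]-1,3-dioxolane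
Conditions: ethylene glycol, p-TsOH·H2O (cat.), toluene, reflux, Dean–Stark trap
Reagents that add atoms: ethylene glycol, OCCO
Why: Acid-catalysed acetalization with azeotropic removal of water masks the aldehyde against hydroxide, n-BuLi and the aryne of the later steps.

Step 3
Reactants: 4 2-[4-(4-bromo-2,6-dimethoxyphenoxy)phenyl]-1,3-dioxolane
Product: 5 4-[4-(1,3-dioxolan-2-yl)phenoxy]-3,5-dimethoxyphenol
Conditions: Pd2(dba)3 (cat.), tBuXPhos (cat.), KOH, 1,4-dioxane/H2O, 100 °C; then aq NaH2PO4 to pH 7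
Reagents that add atoms: potassium hydroxide, [K+].[OH-]
Why: Palladium-catalysed C–O coupling of an aryl bromide with hydroxide (hydroxylation with a bulky biarylphosphine) should work on this bromide, which has no ortho substituent, and the dioxolane tolerates base and the buffered work-up.

Step 4
Reactants: 5 4-[4-(1,3-dioxolan-2-yl)phenoxy]-3,5-dimethoxyphenol
Product: 6 2-bromo-4-[4-(1,3-dioxolan-2-yl)phenoxy]-3,5-dimethoxyphenol
Conditions: NBS (1.0 equiv), CH2Cl2, −40 → 0 °C
Reagents that add atoms: N-bromosuccinimide, O=C1CCC(=O)N1Br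
Why: Electrophilic aromatic bromination: the two free positions ortho to the hydroxyl are equivalent by symmetry and far more activated than the aryloxy ring, so one equivalent at low temperature should give a single monobromide without acid that could harm the acetal.

Step 5
Reactants: 6 2-bromo-4-[4-(1,3-dioxolan-2-yl)phenoxy]-3,5-dimethoxyphenol
Product: 10 4-[4-(1,3-dioxolan-2-yl)phenoxy]-3,5-dimethoxy-2-(trimethylsilyl)phenyl trifluoromethanesulfonate, via silyl ether 7 (not isolated), via aryllithium 8 (not isolated), via lithium phenoxide 9 (not isolated)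
Conditions: HMDS, THF, 65 °C, then evaporation; n-BuLi, THF, −78 °C; PhNTf2, −78 °C → rt; aq NH4Cl
Reagents that add atoms: hexamethyldisilazane, C[Si](C)(C)N[Si](C)(C)C; N-phenylbis(trifluoromethanesulfonimide), O=S(=O)(N(c1ccccc1)S(=O)(=O)C(F)(F)F)C(F)(F)F; n-butyllithium (CCCC[Li]) supplies lithium to 8 and 9 only
Why: O-Silylation, bromine–lithium exchange and the retro-Brook 1,3 O-to-C silyl shift place the silyl group between the phenol oxygen and the methoxy group, and the lithium phenoxide is triflated in the same flask by PhNTf2, which is mild enough for the dioxolane; this is the standard entry to o-silylaryl triflates.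

Step 6
Reactants: 10 4-[4-(1,3-dioxolan-2-yl)phenoxy]-3,5-dimethoxy-2-(trimethylsilyl)phenyl trifluoromethanesulfonate; 11 3-(4-methoxyphenyl)propiolic acid
Product: 14 6-[4-(1,3-dioxolan-2-yl)phenoxy]-5,7-dimethoxy-2-(4-methoxyphenyl)-4H-chromen-4-one, via aryne 12 (not isolated), via hydroxyaryl ynone 13 (not isolated)
Conditions: 11 (1.5 equiv), CsF (4 equiv), THF, 125 °C, sealed tube
Reagents that add atoms: none
Why: Fluoride removes the trimethylsilyl group of 10 with loss of triflate to give aryne 12; the carboxylate of 11 adds through oxygen to the aryne carbon that bore the triflate, and the aryl anion formed beside the methoxy group attacks the ester carbonyl in a 4-exo-trig sense, the four-membered alkoxide collapsing with O-to-C acyl transfer to the phenoxide of ynone 13. This is the fluoride-induced insertion of arynes into the C–O bond of carboxylic acids, the known route to o-hydroxyaryl ketones, which with arylpropiolic acids runs on to flavones. The pyranone closes by 6-endo-dig oxa-Michael addition of the phenoxide to the ynone, so C8a–O1, C4a–C4 and O1–C2 are all made in one flask. No stereocentre is formed. The step needs regioselective addition to the unsymmetrical aryne, which the flanking methoxy group secures by inductive polarization and distortion of the triple bond (oxygen attacks the distal carbon, the later C8a), and it needs 6-endo rather than 5-exo closure, which the aryl-conjugated alkyne terminus and the hot aprotic medium favour; the symmetry of phenol 5 guarantees that 10 is a single isomer.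

Step 7
Reactants: 14 6-[4-(1,3-dioxolan-2-yl)phenoxy]-5,7-dimethoxy-2-(4-methoxyphenyl)-4H-chromen-4-one
Product: 15 4-{[5,7-dimethoxy-2-(4-methoxyphenyl)-4-oxo-4H-chromen-6-yl]oxy}benzaldehyde
Conditions: 1 M aq HCl, THF, rt
Reagents that add atoms: water, O
Why: Acid-catalysed acetal hydrolysis; the flavone and the diaryl ether are stable to dilute acid at room temperature.

Step 8
Reactants: 16 2,4,6-trihydroxyacetophenone
Product: 17 1-[2,4-bis(benzyloxy)-6-hydroxyphenyl]ethanone
Conditions: BnBr (2.1 equiv), K2CO3, DMF, rt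
Reagents that add atoms: benzyl bromide, BrCc1ccccc1
Why: Williamson etherification; the hydroxyl hydrogen-bonded to the acetyl carbonyl is the least nucleophilic, so two equivalents of benzyl bromide should leave one ortho hydroxyl free.

Step 9
Reactants: 15 4-{[5,7-dimethoxy-2-(4-methoxyphenyl)-4-oxo-4H-chromen-6-yl]oxy}benzaldehyde; 17 1-[2,4-bis(benzyloxy)-6-hydroxyphenyl]ethanone
Product: 18 (E)-1-[2,4-bis(benzyloxy)-6-hydroxyphenyl]-3-(4-{[5,7-dimethoxy-2-(4-methoxyphenyl)-4-oxo-4H-chromen-6-yl]oxy}phenyl)prop-2-en-1-one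
Conditions: KOH, EtOH/THF, rt
Reagents that add atoms: none
Why: Claisen–Schmidt aldol condensation of a non-enolizable aldehyde with the methyl ketone; E1cB dehydration should give the thermodynamically favoured E-enone.

Step 10
Reactants: 18 (E)-1-[2,4-bis(benzyloxy)-6-hydroxyphenyl]-3-(4-{[5,7-dimethoxy-2-(4-methoxyphenyl)-4-oxo-4H-chromen-6-yl]oxy}phenyl)prop-2-en-1-one
Product: 19 6-{4-[5,7-bis(benzyloxy)-4-oxo-4H-chromen-2-yl]phenoxy}-5,7-dimethoxy-2-(4-methoxyphenyl)-4H-chromen-4-one
Conditions: iodine (I2, cat.), DMSO, 130 °C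
Reagents that add atoms: none
Why: Iodine-catalysed oxidative cyclization of a 2'-hydroxychalcone (6-endo oxa-Michael addition, then dehydrogenation with DMSO as terminal oxidant) is the standard closure of the flavone pyranone.

Step 11
Reactants: 19 6-{4-[5,7-bis(benzyloxy)-4-oxo-4H-chromen-2-yl]phenoxy}-5,7-dimethoxy-2-(4-methoxyphenyl)-4H-chromen-4-one
Product: 20 cryptomerin B, 5-hydroxy-6-[4-(5,7-dihydroxy-4-oxo-4H-chromen-2-yl)phenoxy]-7-methoxy-2-(4-methoxyphenyl)-4H-chromen-4-one
Conditions: BCl3, pentamethylbenzene, CH2Cl2, −78 °C → rt; then MeOH, H2O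
Reagents that add atoms: none
Why: Lewis-acid ether cleavage: BCl3 with pentamethylbenzene as cation scavenger removes both benzyl ethers, and chelation of boron between the C4 carbonyl and the 5-methoxy oxygen should direct demethylation to that position alone, leaving the 7- and 4'-methyl ethers and the diaryl ether intact.

**Compound list**

1 | 4-bromo-2,6-dimethoxyphenol | COc1cc(Br)cc(OC)c1O | starting material
2 | 4-fluorobenzaldehyde | O=Cc1ccc(F)cc1 | starting material
3 | 4-(4-bromo-2,6-dimethoxyphenoxy)benzaldehyde | COc1cc(Br)cc(OC)c1Oc1ccc(C=O)cc1 | intermediate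
4 | 2-[4-(4-bromo-2,6-dimethoxyphenoxy)phenyl]-1,3-dioxolane | COc1cc(Br)cc(OC)c1Oc1ccc(C2OCCO2)cc1 | intermediate
5 | 4-[4-(1,3-dioxolan-2-yl)phenoxy]-3,5-dimethoxyphenol | COc1cc(O)cc(OC)c1Oc1ccc(C2OCCO2)cc1 | intermediate
6 | 2-bromo-4-[4-(1,3-dioxolan-2-yl)phenoxy]-3,5-dimethoxyphenol | COc1cc(O)c(Br)c(OC)c1Oc1ccc(C2OCCO2)cc1 | intermediate
7 | {2-bromo-4-[4-(1,3-dioxolan-2-yl)phenoxy]-3,5-dimethoxyphenoxy}trimethylsilane | COc1cc(O[Si](C)(C)C)c(Br)c(OC)c1Oc1ccc(C2OCCO2)cc1 | intermediate
8 | {3-[4-(1,3-dioxolan-2-yl)phenoxy]-2,4-dimethoxy-6-[(trimethylsilyl)oxy]phenyl}lithium | COc1cc(O[Si](C)(C)C)c([Li])c(OC)c1Oc1ccc(C2OCCO2)cc1 | intermediate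
9 | lithium 4-[4-(1,3-dioxolan-2-yl)phenoxy]-3,5-dimethoxy-2-(trimethylsilyl)phenolate | [Li+].[O-]c1cc(OC)c(Oc2ccc(C3OCCO3)cc2)c(OC)c1[Si](C)(C)C | intermediate
10 | 4-[4-(1,3-dioxolan-2-yl)phenoxy]-3,5-dimethoxy-2-(trimethylsilyl)phenyl trifluoromethanesulfonate | COc1cc(OS(=O)(=O)C(F)(F)F)c([Si](C)(C)C)c(OC)c1Oc1ccc(C2OCCO2)cc1 | intermediate
11 | 3-(4-methoxyphenyl)propiolic acid | COc1ccc(C#CC(=O)O)cc1 | starting material
12 | 4-[4-(1,3-dioxolan-2-yl)phenoxy]-3,5-dimethoxy-1,2-didehydrobenzene (aryne) | COC1=C(Oc2ccc(C3OCCO3)cc2)C(OC)=CC#C1 | intermediate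
13 | 1-{3-[4-(1,3-dioxolan-2-yl)phenoxy]-6-hydroxy-2,4-dimethoxyphenyl}-3-(4-methoxyphenyl)prop-2-yn-1-one | COc1ccc(C#CC(=O)c2c(O)cc(OC)c(Oc3ccc(C4OCCO4)cc3)c2OC)cc1 | intermediate
14 | 6-[4-(1,3-dioxolan-2-yl)phenoxy]-5,7-dimethoxy-2-(4-methoxyphenyl)-4H-chromen-4-one | COc1ccc(-c2cc(=O)c3c(OC)c(Oc4ccc(C5OCCO5)cc4)c(OC)cc3o2)cc1 | intermediate
15 | 4-{[5,7-dimethoxy-2-(4-methoxyphenyl)-4-oxo-4H-chromen-6-yl]oxy}benzaldehyde | COc1ccc(-c2cc(=O)c3c(OC)c(Oc4ccc(C=O)cc4)c(OC)cc3o2)cc1 | intermediate
16 | 2,4,6-trihydroxyacetophenone | CC(=O)c1c(O)cc(O)cc1O | starting material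
17 | 1-[2,4-bis(benzyloxy)-6-hydroxyphenyl]ethanone | CC(=O)c1c(O)cc(OCc2ccccc2)cc1OCc1ccccc1 | intermediate
18 | (E)-1-[2,4-bis(benzyloxy)-6-hydroxyphenyl]-3-(4-{[5,7-dimethoxy-2-(4-methoxyphenyl)-4-oxo-4H-chromen-6-yl]oxy}phenyl)prop-2-en-1-one | COc1ccc(-c2cc(=O)c3c(OC)c(Oc4ccc(/C=C/C(=O)c5c(O)cc(OCc6ccccc6)cc5OCc5ccccc5)cc4)c(OC)cc3o2)cc1 | intermediate
19 | 6-{4-[5,7-bis(benzyloxy)-4-oxo-4H-chromen-2-yl]phenoxy}-5,7-dimethoxy-2-(4-methoxyphenyl)-4H-chromen-4-one | COc1ccc(-c2cc(=O)c3c(OC)c(Oc4ccc(-c5cc(=O)c6c(OCc7ccccc7)cc(OCc7ccccc7)cc6o5)cc4)c(OC)cc3o2)cc1 | intermediate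
20 | cryptomerin B | COc1ccc(-c2cc(=O)c3c(O)c(Oc4ccc(-c5cc(=O)c6c(O)cc(O)cc6o5)cc4)c(OC)cc3o2)cc1 | target

**Step count**

Total step count: 11.
Longest linear sequence: 10 steps (from 1 to 20 through steps 1–7 and 9–11; step 8 is a one-step branch).

**Steps most likely to fail**

Step 6 (aryne insertion and flavone closure). The aryl anion may be protonated before the acyl shift, which would stop the sequence at the aryl ester. Addition to the aryne may also be less regioselective than expected on this crowded ring, or the phenoxide may close 5-exo to an aurone. The fallback sets out from phenol 5 and comes back at flavone 14. Phenol 5 is iodinated with N-iodosuccinimide at the same ortho position to give 4-[4-(1,3-dioxolan-2-yl)phenoxy]-2-iodo-3,5-dimethoxyphenol F1. F1 then undergoes the palladium-catalysed carbonylative Sonogashira annulation with 4-ethynylanisole under CO (PdCl2(PPh3)2, Et2NH, 120 °C). The o-hydroxyaryl ynone formed there is trapped by the amine as an enaminone and should close only in the 6-endo sense to 14.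

Step 9 (Claisen–Schmidt condensation). Hydroxide may open the pyranone of flavone unit A by retro-oxa-Michael addition and retro-Claisen cleavage, and enolization of the hindered, deprotonated acetophenone may be slow. The fallback sets out from aldehyde 15 (with 17) and comes back at 19, bypassing 18 and step 10. Pinnick oxidation (NaClO2, NaH2PO4, 2-methyl-2-butene, t-BuOH/H2O) gives 4-{[5,7-dimethoxy-2-(4-methoxyphenyl)-4-oxo-4H-chromen-6-yl]oxy}benzoic acid F2. Oxalyl chloride with catalytic DMF gives 4-{[5,7-dimethoxy-2-(4-methoxyphenyl)-4-oxo-4H-chromen-6-yl]oxy}benzoyl chloride F3. F3 acylates the lithium dianion of 17 (LiN(SiMe3)2, THF, −78 °C), a Baker–Venkataraman-type C-acylation without hydroxide, to give 1-[2,4-bis(benzyloxy)-6-hydroxyphenyl]-3-(4-{[5,7-dimethoxy-2-(4-methoxyphenyl)-4-oxo-4H-chromen-6-yl]oxy}phenyl)propane-1,3-dione F4. Acid-catalysed cyclodehydration (p-TsOH, toluene, 90 °C) then closes the second pyranone to 19.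

Step 11 (global unmasking with BCl3). Demethylation at C5 may stop short while the benzyl ethers are already gone, or prolonged exposure may start to remove the 7- or 4'-methyl ether. The fallback sets out from 19 and comes back at 20, separating the two events. Hydrogenolysis (H2, palladium on carbon, THF/MeOH) removes the benzyl groups to give 6-[4-(5,7-dihydroxy-4-oxo-4H-chromen-2-yl)phenoxy]-5,7-dimethoxy-2-(4-methoxyphenyl)-4H-chromen-4-one F5. AlCl3 in MeCN at 50 °C then cleaves only the carbonyl-chelated 5-methyl ether to give 20.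

**Further compounds**

F1 | step 6 | 4-[4-(1,3-dioxolan-2-yl)phenoxy]-2-iodo-3,5-dimethoxyphenol | COc1cc(O)c(I)c(OC)c1Oc1ccc(C2OCCO2)cc1
F2 | step 9 | 4-{[5,7-dimethoxy-2-(4-methoxyphenyl)-4-oxo-4H-chromen-6-yl]oxy}benzoic acid | COc1ccc(-c2cc(=O)c3c(OC)c(Oc4ccc(C(=O)O)cc4)c(OC)cc3o2)cc1
F3 | step 9 | 4-{[5,7-dimethoxy-2-(4-methoxyphenyl)-4-oxo-4H-chromen-6-yl]oxy}benzoyl chloride | COc1ccc(-c2cc(=O)c3c(OC)c(Oc4ccc(C(Cl)=O)cc4)c(OC)cc3o2)cc1
F4 | step 9 | 1-[2,4-bis(benzyloxy)-6-hydroxyphenyl]-3-(4-{[5,7-dimethoxy-2-(4-methoxyphenyl)-4-oxo-4H-chromen-6-yl]oxy}phenyl)propane-1,3-dione | COc1ccc(-c2cc(=O)c3c(OC)c(Oc4ccc(C(=O)CC(=O)c5c(O)cc(OCc6ccccc6)cc5OCc5ccccc5)cc4)c(OC)cc3o2)cc1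
F5 | step 11 | 6-[4-(5,7-dihydroxy-4-oxo-4H-chromen-2-yl)phenoxy]-5,7-dimethoxy-2-(4-methoxyphenyl)-4H-chromen-4-one | COc1ccc(-c2cc(=O)c3c(OC)c(Oc4ccc(-c5cc(=O)c6c(O)cc(O)cc6o5)cc4)c(OC)cc3o2)cc1
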